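**Retrosynthetic overview**

1. The target is fisetinidol-(4β→8)-catechin-(6→4α)-fisetinidol. The last bond made is C-4 of the 4α unit to catechin C-6, by acid-mediated capture of the flavan-4-yl cation from mollisacacidin 20 (fustin 19 + NaBH4) by the free biflavanoid 18.
2. Ring C of the 4β unit is built, not imported: a [3+3] annulation joins resorcinol (O-1/C-8a/C-4a) to the C-4/C-3/C-2 triad, held on catechin C-8 as a carbinol next to a trans-oxirane (12). This forms C-4–C-4a and O-1–C-2 in one flask.
3. Enabling feature: C-4 of this unit is benzylic to catechin ring A at C-8 (O-7 and O-1 ortho, O-5 para), so it ionises under mild acid. Ring A of the unit is a plain resorcinol whose C-4 and C-6 are equivalent and each has an ortho hydroxyl. C-2 is benzylic to ring B, which steers 6-endo oxirane opening.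
4. 12 comes from 8-lithio-penta-O-benzylcatechin and the (2R,3S)-epoxy aldehyde 10. A Sharpless epoxidation (step 7) is the only catalytic stereo-setting event: it sets C-2 and C-3, and C-4 is relayed from them.
5. Ring order: catechin rings (bought) → ring C of the 4β unit (step 10; its rings A and B come from resorcinol and 3,4-dihydroxybenzaldehyde) → rings of the 4α unit arrive intact from fustin (step 14).

Key step: step 10

Remark on the chemistry: (2R,3R)-fustin is assumed to be a commercially available natural product. Carbinol 12 is carried as a mixture of both epimers at the carbinol carbon, because that carbon becomes planar in step 10.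

**Route**

Step 1
Reactants: 1 (+)-catechin
Product: 2 5,7,3',4'-tetra-O-benzyl-(+)-catechin
Conditions: BnBr (4.4 equiv), K2CO3, DMF, 0 °C to rt, argon
Reagents that add atoms: benzyl bromide, BrCc1ccccc1
Why: Williamson etherification; the four phenols are alkylated by K2CO3/BnBr while the secondary 3-OH is left, and the mild base at low temperature leaves C-2 and C-3 untouched.

Step 2
Reactants: 2 5,7,3',4'-tetra-O-benzyl-(+)-catechin
Product: 3 3,5,7,3',4'-penta-O-benzyl-(+)-catechin
Conditions: NaH, BnBr, n-Bu4NI (cat.), DMF, 0 °C to rt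
Reagents that add atoms: benzyl bromide, BrCc1ccccc1
Why: Williamson etherification of the remaining secondary alcohol through its sodium alkoxide; no stereocentre is affected.

Step 3
Reactants: 3 3,5,7,3',4'-penta-O-benzyl-(+)-catechin
Product: 4 8-bromo-3,5,7,3',4'-penta-O-benzyl-(+)-catechin
Conditions: NBS (1.0 equiv), CH2Cl2, −78 °C to rt
Reagents that add atoms: N-bromosuccinimide, O=C1CCC(=O)N1Br
Why: electrophilic aromatic bromination; in 5,7-di-O-benzyl flavan-3-ol ethers C-8 is the more reactive and accessible ring A position, so one equivalent of NBS should give the 8-bromide.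

Step 4
Reactants: 5 3,4-dihydroxybenzaldehyde
Product: 6 3,4-bis(pivaloyloxy)benzaldehyde
Conditions: PivCl (2.4 equiv), Et3N, DMAP (cat.), CH2Cl2, 0 °C to rt
Reagents that add atoms: pivaloyl chloride, CC(C)(C)C(Cl)=O
Why: DMAP-catalysed acylation of both phenols; the pivalates make ring B of the future upper unit electron-poor so that its oxirane survives until the key step.

Step 5
Reactants: 6 3,4-bis(pivaloyloxy)benzaldehyde
Product: 7 (E)-3-[3,4-bis(pivaloyloxy)phenyl]prop-2-enal
Conditions: Ph3P=CHCHO (1.1 equiv), toluene, 80 °C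
Reagents that add atoms: (triphenylphosphoranylidene)acetaldehyde, O=CC=P(c1ccccc1)(c1ccccc1)c1ccccc1
Why: Wittig olefination with a stabilised ylide gives the E-enal by two-carbon homologation; the aryl esters are inert to the ylide.

Step 6
Reactants: 7 (E)-3-[3,4-bis(pivaloyloxy)phenyl]prop-2-enal
Product: 8 (E)-3-[3,4-bis(pivaloyloxy)phenyl]prop-2-en-1-ol
Conditions: NaBH4, CeCl3·7H2O, MeOH/THF, −40 °C
Reagents that add atoms: none
Why: Luche reduction gives clean 1,2-reduction of the enal, and aryl pivalates are not touched by NaBH4 at low temperature.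

Step 7
Reactants: 8 (E)-3-[3,4-bis(pivaloyloxy)phenyl]prop-2-en-1-ol
Product: 9 [(2S,3S)-3-(3,4-bis(pivaloyloxy)phenyl)oxiran-2-yl]methanol
Conditions: Ti(OiPr)4 (10 mol%), L-(+)-diisopropyl tartrate (12 mol%), t-BuOOH (2 equiv), 4 Å MS, CH2Cl2, −20 °C
Reagents that add atoms: tert-butyl hydroperoxide, CC(C)(C)OO
Why: Sharpless asymmetric epoxidation; with L-(+)-diisopropyl tartrate the E-cinnamyl alcohol should give the (2S,3S)-epoxy alcohol, so both new stereocentres (the future C-2 and C-3 of the upper flavan unit) are set by the chiral titanium tartrate catalyst.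

Step 8
Reactants: 9 [(2S,3S)-3-(3,4-bis(pivaloyloxy)phenyl)oxiran-2-yl]methanol
Product: 10 (2R,3S)-3-[3,4-bis(pivaloyloxy)phenyl]oxirane-2-carbaldehyde
Conditions: Dess–Martin periodinane (1.3 equiv), NaHCO3, CH2Cl2, 0 °C to rt; used at once
Reagents that add atoms: none
Why: buffered Dess–Martin oxidation converts the primary alcohol into the aldehyde without opening or epimerising the oxirane.

Step 9
Reactants: 4 8-bromo-3,5,7,3',4'-penta-O-benzyl-(+)-catechin; 10 (2R,3S)-3-[3,4-bis(pivaloyloxy)phenyl]oxirane-2-carbaldehyde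
Product: 12 [(2S,3S)-3-(3,4-bis(pivaloyloxy)phenyl)oxiran-2-yl](3,5,7,3',4'-penta-O-benzylcatechin-8-yl)methanol as both carbinol epimers, via 8-lithio-penta-O-benzylcatechin 11 (not isolated)
Conditions: n-BuLi (1.05 equiv), THF, −78 °C; then 10 (1.2 equiv), −78 °C; sat. aq. NH4Cl at −78 °C
Reagents that add atoms: none
Why: bromine–lithium exchange followed by 1,2-addition of the aryllithium to the aldehyde, which at −78 °C is far more electrophilic than the hindered aryl pivalates; the new carbinol centre is not controlled and need not be, since it is ionised in step 10.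

Step 10
Reactants: 12 epoxy carbinol (both epimers); 13 resorcinol (benzene-1,3-diol)
Product: 16 3',4'-di-O-pivaloylfisetinidol-(4β→8)-3,5,7,3',4'-penta-O-benzylcatechin, via benzylic cation 14 (not isolated), via Friedel-Crafts epoxy phenol 15 (not isolated)
Conditions: resorcinol (5 equiv), (PhO)2P(O)OH (10 mol%), (CF3)2CHOH/CH2Cl2 1:4, −40 °C to 20 °C
Reagents that add atoms: none
Why: Proposed new method: a dehydrative Friedel–Crafts arylation of an α,β-epoxy benzylic alcohol followed in the same flask by phenol–oxirane opening is proposed as a formal [3+3] annulation, the closest known reaction types being the acid-promoted Friedel–Crafts benzylation of phenols by electron-rich benzylic alcohols in fluorinated alcohol and the acid-catalysed 6-endo cyclisation of 2-(3-aryloxiranylmethyl)phenols to 2,3-trans-flavan-3-ols. The acid should ionise only the carbinol of 12, because cation 14 is carried by catechin ring A (O-7 and O-1 ortho, O-5 para to C-8) whereas the oxirane sits on a ring B made electron-poor by two pivalates, and resorcinol then attacks through C-4, which is para to one hydroxyl, ortho to the other and equivalent to C-6 by symmetry, to give 15 (new C-4–C-4a bond). The new stereocentre C-4 is controlled by the oxirane: in 14 the C-3 hydrogen lies in the plane of the cation to avoid allylic 1,3-strain with the ortho oxygens, so the two faces carry the oxirane oxygen and the oxirane carbon C-2, and attack past the small oxygen, anti to the C-3–C-2 bond and assisted by a hydrogen bond from the incoming phenol, should give the 3,4-cis (4β) arrangement. The hydroxyl ortho to the new bond then opens the oxirane at the benzylic carbon C-2 with inversion in a 6-endo closure of ring C (new O-1–C-2 bond), which turns the trans-oxirane into the 2,3-trans relation and leaves C-3 untouched, so C-2 and C-3 derive from step 7 and C-4 is relayed from them. The selectivities needed are carbinol ionisation before oxirane opening, C- over O-alkylation of resorcinol, 6-endo over 5-exo opening (C-2 is benzylic and C-3 is screened by the adjacent diarylmethine) and the face selectivity at C-4, and the excess of resorcinol suppresses double alkylation.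

Step 11
Reactants: 16 3',4'-di-O-pivaloylfisetinidol-(4β→8)-3,5,7,3',4'-penta-O-benzylcatechin
Product: 17 fisetinidol-(4β→8)-3,5,7,3',4'-penta-O-benzylcatechin
Conditions: iBu2AlH (8 equiv), CH2Cl2, −78 °C; aq. Rochelle salt
Reagents that add atoms: none
Why: reductive cleavage of the two aryl pivalates by excess iBu2AlH; benzyl ethers and the flavan skeleton are inert, and no free phenoxide is generated in protic basic medium, so C-2 of the upper unit cannot epimerise.

Step 12
Reactants: 17 fisetinidol-(4β→8)-3,5,7,3',4'-penta-O-benzylcatechin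
Product: 18 fisetinidol-(4β→8)-catechin
Conditions: H2 (1 atm), Pd(OH)2/C, THF/MeOH 1:1, rt
Reagents that add atoms: none
Why: hydrogenolysis of the five benzyl ethers under neutral conditions; the cyclic benzylic C–O bonds and the C-4–C-8 bond of oligoflavanoids survive short hydrogenolysis at atmospheric pressure.

Step 13
Reactants: 19 (2R,3R)-fustin
Product: 20 (2R,3S,4R)-mollisacacidin (2,3-trans-3,4-trans-flavan-3,3',4,4',7-pentol)
Conditions: NaBH4, EtOH, 0 °C to rt
Reagents that add atoms: none
Why: NaBH4 reduction of the dihydroflavonol ketone; axial delivery of hydride should give mainly the all-equatorial 3,4-trans diol, and the C-4 configuration is in any case erased in step 14.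

Step 14
Reactants: 18 fisetinidol-(4β→8)-catechin; 20 (2R,3S,4R)-mollisacacidin
Product: 22 fisetinidol-(4β→8)-catechin-(6→4α)-fisetinidol (target), via fisetinidol C-4 cation 21 (not isolated)
Conditions: 0.1 M HCl (aq), 25 °C, N2; Sephadex LH-20 (EtOH)
Reagents that add atoms: none
Why: acid-mediated formation of the flavan-4-yl cation (protonated p-quinone methide) from the 7-hydroxyflavan-3,4-diol and Friedel–Crafts capture; C-6 of the catechin unit is the only free position of the phloroglucinol-type ring A and is far more nucleophilic than the resorcinol-type rings, and attack on the 2,3-trans cation from the face opposite the 3-hydroxyl should give mainly the 3,4-trans (4α) bond.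

**Compound list**

1 | (+)-catechin, (2R,3S)-flavan-3,3',4',5,7-pentol | Oc1cc(O)c2c(c1)O[C@H](c1ccc(O)c(O)c1)[C@@H](O)C2 | starting material
2 | 5,7,3',4'-tetra-O-benzyl-(+)-catechin (3-OH free) | C(c1ccccc1)Oc1cc(OCc2ccccc2)c2c(c1)O[C@H](c1ccc(OCc3ccccc3)c(OCc3ccccc3)c1)[C@@H](O)C2 | intermediate
3 | 3,5,7,3',4'-penta-O-benzyl-(+)-catechin | C(c1ccccc1)Oc1cc(OCc2ccccc2)c2c(c1)O[C@H](c1ccc(OCc3ccccc3)c(OCc3ccccc3)c1)[C@@H](OCc1ccccc1)C2 | intermediate
4 | 8-bromo-3,5,7,3',4'-penta-O-benzyl-(+)-catechin | C(c1ccccc1)Oc1cc(OCc2ccccc2)c2c(c1Br)O[C@H](c1ccc(OCc3ccccc3)c(OCc3ccccc3)c1)[C@@H](OCc1ccccc1)C2 | intermediate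
5 | 3,4-dihydroxybenzaldehyde | O=Cc1ccc(O)c(O)c1 | starting material
6 | 3,4-bis(pivaloyloxy)benzaldehyde | O=Cc1ccc(OC(=O)C(C)(C)C)c(OC(=O)C(C)(C)C)c1 | intermediate
7 | (E)-3-[3,4-bis(pivaloyloxy)phenyl]prop-2-enal | O=C/C=C/c1ccc(OC(=O)C(C)(C)C)c(OC(=O)C(C)(C)C)c1 | intermediate
8 | (E)-3-[3,4-bis(pivaloyloxy)phenyl]prop-2-en-1-ol | OC/C=C/c1ccc(OC(=O)C(C)(C)C)c(OC(=O)C(C)(C)C)c1 | intermediate
9 | [(2S,3S)-3-(3,4-bis(pivaloyloxy)phenyl)oxiran-2-yl]methanol (trans-oxirane) | OC[C@@H]1O[C@H]1c1ccc(OC(=O)C(C)(C)C)c(OC(=O)C(C)(C)C)c1 | intermediate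
10 | (2R,3S)-3-[3,4-bis(pivaloyloxy)phenyl]oxirane-2-carbaldehyde | O=C[C@@H]1O[C@H]1c1ccc(OC(=O)C(C)(C)C)c(OC(=O)C(C)(C)C)c1 | intermediate
11 | 8-lithio-3,5,7,3',4'-penta-O-benzyl-(+)-catechin (not isolated) | C(c1ccccc1)Oc1cc(OCc2ccccc2)c2c(c1[Li])O[C@H](c1ccc(OCc3ccccc3)c(OCc3ccccc3)c1)[C@@H](OCc1ccccc1)C2 | intermediate
12 | [(2S,3S)-3-(3,4-bis(pivaloyloxy)phenyl)oxiran-2-yl](3,5,7,3',4'-penta-O-benzylcatechin-8-yl)methanol, both epimers at the carbinol carbon | C(c1ccccc1)Oc1cc(OCc2ccccc2)c2c(c1C(O)[C@@H]1O[C@H]1c1ccc(OC(=O)C(C)(C)C)c(OC(=O)C(C)(C)C)c1)O[C@H](c1ccc(OCc3ccccc3)c(OCc3ccccc3)c1)[C@@H](OCc1ccccc1)C2 | intermediate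
13 | resorcinol (benzene-1,3-diol) | Oc1cccc(O)c1 | starting material
14 | benzylic cation at the former carbinol carbon of 12, oxirane intact (not isolated) | C(c1ccccc1)Oc1cc(OCc2ccccc2)c2c(c1[CH+][C@@H]1O[C@H]1c1ccc(OC(=O)C(C)(C)C)c(OC(=O)C(C)(C)C)c1)O[C@H](c1ccc(OCc3ccccc3)c(OCc3ccccc3)c1)[C@@H](OCc1ccccc1)C2 | intermediate
15 | Friedel–Crafts adduct: 2,4-dihydroxyphenyl group on the former carbinol carbon (configuration leading to 4β), oxirane intact (not isolated) | C(c1ccccc1)Oc1cc(OCc2ccccc2)c2c(c1[C@@H](c1ccc(O)cc1O)[C@@H]1O[C@H]1c1ccc(OC(=O)C(C)(C)C)c(OC(=O)C(C)(C)C)c1)O[C@H](c1ccc(OCc3ccccc3)c(OCc3ccccc3)c1)[C@@H](OCc1ccccc1)C2 | intermediate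
16 | 3',4'-di-O-pivaloylfisetinidol-(4β→8)-3,5,7,3',4'-penta-O-benzylcatechin (upper unit 2,3-trans-3,4-cis; 3-OH and 7-OH free) | Oc1ccc2c(c1)O[C@H](c1ccc(OC(=O)C(C)(C)C)c(OC(=O)C(C)(C)C)c1)[C@@H](O)[C@H]2c1c(OCc2ccccc2)cc(OCc2ccccc2)c2c1O[C@H](c1ccc(OCc3ccccc3)c(OCc3ccccc3)c1)[C@@H](OCc1ccccc1)C2 | intermediate
17 | fisetinidol-(4β→8)-3,5,7,3',4'-penta-O-benzylcatechin | Oc1ccc2c(c1)O[C@H](c1ccc(O)c(O)c1)[C@@H](O)[C@H]2c1c(OCc2ccccc2)cc(OCc2ccccc2)c2c1O[C@H](c1ccc(OCc3ccccc3)c(OCc3ccccc3)c1)[C@@H](OCc1ccccc1)C2 | intermediate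
18 | fisetinidol-(4β→8)-catechin | Oc1ccc2c(c1)O[C@H](c1ccc(O)c(O)c1)[C@@H](O)[C@H]2c1c(O)cc(O)c2c1O[C@H](c1ccc(O)c(O)c1)[C@@H](O)C2 | intermediate
19 | (2R,3R)-fustin, (2R,3R)-3,7,3',4'-tetrahydroxyflavanone | O=C1c2ccc(O)cc2O[C@H](c2ccc(O)c(O)c2)[C@H]1O | starting material
20 | (2R,3S,4R)-mollisacacidin, 2,3-trans-3,4-trans-flavan-3,3',4,4',7-pentol | Oc1ccc2c(c1)O[C@H](c1ccc(O)c(O)c1)[C@@H](O)[C@@H]2O | intermediate
21 | fisetinidol C-4 carbocation (protonated p-quinone methide; not isolated) | Oc1ccc2c(c1)O[C@H](c1ccc(O)c(O)c1)[C@@H](O)[CH+]2 | intermediate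
22 | fisetinidol-(4β→8)-catechin-(6→4α)-fisetinidol | Oc1ccc2c(c1)O[C@H](c1ccc(O)c(O)c1)[C@@H](O)[C@H]2c1c(O)c([C@@H]2c3ccc(O)cc3O[C@H](c3ccc(O)c(O)c3)[C@H]2O)c(O)c2c1O[C@H](c1ccc(O)c(O)c1)[C@@H](O)C2 | target

**Step count and risks**

Total step count: 14. Longest linear sequence: 10 steps (steps 4–12 and 14, from 3,4-dihydroxybenzaldehyde 5).

Steps most likely to fail:

1. Step 10 (proposed new method). What may go wrong: resorcinol may attack the wrong face of cation 14, the oxirane may open before the Friedel–Crafts event, or closure may go 5-exo. Fallback with known chemistry: (+)-catechin 1 and mollisacacidin 20 (from step 13) are condensed in 0.1 M aqueous HCl at 25 °C. The flavan-4-yl cation should be captured mainly at catechin C-8 to give fisetinidol-(4α→8)-catechin F1 together with its 4β epimer 18 as the minor component. 18 is separated on Sephadex LH-20 and re-enters the route at compound 18, before step 14.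

2. Step 14. What may go wrong: self-condensation of the flavan-3,4-diol and further alkylation of the product may compete with the slow attack at the hindered C-6, and face selectivity at the new C-4 may be incomplete. Fallback: mollisacacidin 20 is converted with benzyl mercaptan in acetic acid into 4α-benzylsulfanylfisetinidol F2 (mainly 3,4-trans; either C-4 epimer serves). This isolable electrophile is then coupled with 18 by thiophilic activation with AgBF4 in THF at 0 °C, so that the cation is released in a controlled amount under non-protic conditions. The fallback sets out from 20 and 18 and returns at the target 22.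

3. Step 9. What may go wrong: the basic, hindered aryllithium may decompose the epoxy aldehyde (proton transfer, ring opening) instead of adding to it, and attack on the pivalates may compete. Fallback: epoxy alcohol 9 is oxidised (TEMPO cat., PhI(OAc)2, MeCN/H2O) to (2R,3S)-3-[3,4-bis(pivaloyloxy)phenyl]oxirane-2-carboxylic acid F3. F3 is coupled with MeNHOMe·HCl (EDC·HCl, N-methylmorpholine) to the Weinreb amide F4. Aryllithium 11 (from 4) is acylated with F4 at −78 °C to give the epoxy ketone F5, which is reduced with NaBH4/CeCl3 in MeOH to 12. The fallback sets out from 9 and 4 and returns at 12.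

**Further compounds**

F1 | step 10 | fisetinidol-(4α→8)-catechin | Oc1ccc2c(c1)O[C@H](c1ccc(O)c(O)c1)[C@@H](O)[C@@H]2c1c(O)cc(O)c2c1O[C@H](c1ccc(O)c(O)c1)[C@@H](O)C2
F2 | step 14 | 4α-benzylsulfanylfisetinidol, (2R,3R,4R), 3,4-trans | Oc1ccc2c(c1)O[C@H](c1ccc(O)c(O)c1)[C@@H](O)[C@@H]2SCc1ccccc1
F3 | step 9 | (2R,3S)-3-[3,4-bis(pivaloyloxy)phenyl]oxirane-2-carboxylic acid | OC(=O)[C@@H]1O[C@H]1c1ccc(OC(=O)C(C)(C)C)c(OC(=O)C(C)(C)C)c1
F4 | step 9 | (2R,3S)-N-methoxy-N-methyl-3-[3,4-bis(pivaloyloxy)phenyl]oxirane-2-carboxamide | CON(C)C(=O)[C@@H]1O[C@H]1c1ccc(OC(=O)C(C)(C)C)c(OC(=O)C(C)(C)C)c1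
F5 | step 9 | [(2R,3S)-3-(3,4-bis(pivaloyloxy)phenyl)oxiran-2-yl](3,5,7,3',4'-penta-O-benzylcatechin-8-yl)methanone | C(c1ccccc1)Oc1cc(OCc2ccccc2)c2c(c1C(=O)[C@@H]1O[C@H]1c1ccc(OC(=O)C(C)(C)C)c(OC(=O)C(C)(C)C)c1)O[C@H](c1ccc(OCc3ccccc3)c(OCc3ccccc3)c1)[C@@H](OCc1ccccc1)C2
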